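**Assumption:** the SMILES encodes the trans-(2R,3R) benzodioxane, with the ring oxygen para to the styryl group on the catechol-bearing carbon; the route is planned for exactly that isomer.

## Retrosynthetic overview
1. Maackin (14) ⇐ global MOM removal from hexa-MOM trans-benzodioxane 13.
2. The dioxane ring is the only ring made (all benzene rings are purchased); it is closed last by stereoretentive intramolecular Pd aryl C–O coupling of syn bromo-alcohol 12.
3. Key step: both stereocentres are set in one operation by Ru-TsDPEN transfer hydrogenation with dynamic kinetic resolution (ATH-DKR) of the racemic, configurationally labile α-aryloxy ketone 11.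
4. 11 ⇐ SN2 etherification of desyl-type bromide 6 with bromostilbene phenol 10.
5. 6 ⇐ Pd α-arylation of acetophenone 4 with aryl bromide 2; 10 ⇐ C–I-selective Heck of 2-bromo-5-iodophenol with styrene 8, itself made from the same bromide 2.

## Route

**Step 1**
Reactants: 1, 5-bromobenzene-1,3-diol
Product: 2, 1-bromo-3,5-bis(methoxymethoxy)benzene
Conditions: MOMCl, i-Pr2NEt, CH2Cl2, 0 °C → rt
Reagents that add atoms: chloromethyl methyl ether (MOMCl), COCCl
Why: Williamson-type O-alkylation (MOM acetal protection) of both phenols; the aryl bromide is inert.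

**Step 2**
Reactants: 3, 1-(3,4-dihydroxyphenyl)ethan-1-one
Product: 4, 1-[3,4-bis(methoxymethoxy)phenyl]ethan-1-one
Conditions: MOMCl, i-Pr2NEt, CH2Cl2, 0 °C → rt
Reagents that add atoms: chloromethyl methyl ether (MOMCl), COCCl
Why: MOM protection of the catechol under mild amine base; the ketone is untouched.

**Step 3**
Reactants: 4, 1-[3,4-bis(methoxymethoxy)phenyl]ethan-1-one (1.2 equiv); 2, 1-bromo-3,5-bis(methoxymethoxy)benzene
Product: 5, 1-[3,4-bis(methoxymethoxy)phenyl]-2-[3,5-bis(methoxymethoxy)phenyl]ethan-1-one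
Conditions: Pd2(dba)3, Xantphos, NaOtBu, THF, 70 °C
Reagents that add atoms: none
Why: Buchwald–Hartwig-type Pd-catalysed ketone α-arylation; the methyl ketone enolate couples once with the aryl bromide (second arylation is sterically slow) and MOM ethers tolerate NaOtBu.

**Step 4**
Reactants: 5, the deoxybenzoin from step 3
Product: 6, rac-2-bromo-1-[3,4-bis(methoxymethoxy)phenyl]-2-[3,5-bis(methoxymethoxy)phenyl]ethan-1-one
Conditions: LiHMDS, TMSCl, THF, −78 °C; then NBS, −78 → 0 °C
Reagents that add atoms: N-bromosuccinimide, O=C1CCC(=O)N1Br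
Why: Silyl enol ether formation then electrophilic α-bromination; the enol ether is far more nucleophilic than the MOM-protected rings and no HBr is formed, so ring bromination and MOM loss are avoided (the new centre is racemic and is reset later).

**Step 5**
Reactants: 2, 1-bromo-3,5-bis(methoxymethoxy)benzene; 7, potassium vinyltrifluoroborate
Product: 8, 1-ethenyl-3,5-bis(methoxymethoxy)benzene
Conditions: PdCl2(dppf), Cs2CO3, THF/H2O (9:1), 80 °C
Reagents that add atoms: none (vinyl group comes from 7)
Why: Suzuki–Miyaura (Molander) vinylation of an unhindered aryl bromide.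

**Step 6**
Reactants: 8, 1-ethenyl-3,5-bis(methoxymethoxy)benzene; 9, 2-bromo-5-iodophenol
Product: 10, 2-bromo-5-[(E)-2-[3,5-bis(methoxymethoxy)phenyl]ethenyl]phenol
Conditions: Pd(OAc)2, n-Bu4NCl, NaHCO3, DMF, 70 °C
Reagents that add atoms: none
Why: Mizoroki–Heck reaction under ligand-free Jeffery conditions; oxidative addition at C–I is much faster than at the electron-rich C–Br ortho to the phenol, and syn-insertion/syn-β-H elimination gives the E-stilbene.

**Step 7**
Reactants: 6, the α-bromo ketone; 10, the bromostilbene phenol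
Product: 11, rac-2-{2-bromo-5-[(E)-2-[3,5-bis(methoxymethoxy)phenyl]ethenyl]phenoxy}-1-[3,4-bis(methoxymethoxy)phenyl]-2-[3,5-bis(methoxymethoxy)phenyl]ethan-1-one
Conditions: K2CO3, acetone, rt, N2
Reagents that add atoms: none
Why: Williamson SN2 etherification of the phenoxide on a benzylic α-keto bromide with no β-hydrogens; this fixes the regiochemistry (the oxygen meta to the styryl group ends up on the carbon bearing the 3,5-dioxygenated ring), and the new centre is deliberately racemic.

**Step 8 (key step)**
Reactants: 11, the racemic α-aryloxy ketone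
Product: 12, (1R,2R)-2-{2-bromo-5-[(E)-2-[3,5-bis(methoxymethoxy)phenyl]ethenyl]phenoxy}-1-[3,4-bis(methoxymethoxy)phenyl]-2-[3,5-bis(methoxymethoxy)phenyl]ethan-1-ol (syn/threo)
Conditions: RuCl[(S,S)-TsDPEN](p-cymene) (2 mol%), HCO2H–Et3N (5:2), DMF, 40 °C
Reagents that add atoms: none (formic acid delivers only H)
Why: Proposed new method: Noyori–Ikariya ATH with DKR applied to an α-aryl-α-aryloxy ketone, a substrate class I am treating as unproven; the doubly activated α-H (benzylic, α-keto, α-OAr) enolises rapidly with Et3N so the two enantiomers of 11 interconvert, the (S,S)-catalyst delivers hydride to the carbonyl face that gives the (1R) carbinol (same facial sense as benzoin → (R,R)-hydrobenzoin), and a polar Felkin–Anh transition state (C–OAr anti to the incoming Ru–H) selects the α-(R) enantiomer to give the syn (1R,2R) alcohol; the closest known reactions are ATH-DKR of benzoins to syn-hydrobenzoins and of α-alkoxy-β-keto esters to syn products, and the stilbene, aryl bromide and MOM ethers are inert to Ru–H/formate.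

**Step 9**
Reactants: 12, the (1R,2R) bromo-alcohol
Product: 13, (2R,3R)-2-[3,4-bis(methoxymethoxy)phenyl]-3-[3,5-bis(methoxymethoxy)phenyl]-6-[(E)-2-[3,5-bis(methoxymethoxy)phenyl]ethenyl]-2,3-dihydro-1,4-benzodioxine (trans)
Conditions: Pd(OAc)2, 2-(di-tert-butylphosphino)-1,1′-binaphthyl, Cs2CO3, toluene, 70 °C
Reagents that add atoms: none
Why: Buchwald-type intramolecular Pd-catalysed aryl C–O etherification; the bond forms at the aryl carbon, so both sp3 centres are retained and the syn (1R,2R) alcohol gives the trans (2R,3R) dioxane, while the bulky ligand favours C–O reductive elimination over β-hydride elimination.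

**Step 10**
Reactants: 13, the hexa-MOM benzodioxane
Product: 14, Maackin, (2R,3R)-2-(3,4-dihydroxyphenyl)-3-(3,5-dihydroxyphenyl)-6-[(E)-2-(3,5-dihydroxyphenyl)ethenyl]-2,3-dihydro-1,4-benzodioxine
Conditions: 3 M HCl (aq), MeOH/THF, 45 °C, degassed (Ar)
Reagents that add atoms: none
Why: Acid-catalysed hydrolysis of the six phenolic MOM acetals; C3 has no ionisation pathway, and any reversible p-hydroxybenzylic ionisation at C2 re-closes to the thermodynamically preferred trans ring, so the configuration is preserved.

## Compound list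
1 | 5-bromobenzene-1,3-diol | Oc1cc(O)cc(Br)c1 | starting material
2 | 1-bromo-3,5-bis(methoxymethoxy)benzene | COCOc1cc(Br)cc(OCOC)c1 | intermediate
3 | 1-(3,4-dihydroxyphenyl)ethan-1-one | CC(=O)c1ccc(O)c(O)c1 | starting material
4 | 1-[3,4-bis(methoxymethoxy)phenyl]ethan-1-one | CC(=O)c1ccc(OCOC)c(OCOC)c1 | intermediate
5 | 1-[3,4-bis(methoxymethoxy)phenyl]-2-[3,5-bis(methoxymethoxy)phenyl]ethan-1-one | COCOc1cc(CC(=O)c2ccc(OCOC)c(OCOC)c2)cc(OCOC)c1 | intermediate
6 | rac-2-bromo-1-[3,4-bis(methoxymethoxy)phenyl]-2-[3,5-bis(methoxymethoxy)phenyl]ethan-1-one | COCOc1cc(C(Br)C(=O)c2ccc(OCOC)c(OCOC)c2)cc(OCOC)c1 | intermediate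
7 | potassium vinyltrifluoroborate | C=C[B-](F)(F)F.[K+] | starting material
8 | 1-ethenyl-3,5-bis(methoxymethoxy)benzene | C=Cc1cc(OCOC)cc(OCOC)c1 | intermediate
9 | 2-bromo-5-iodophenol | Oc1cc(I)ccc1Br | starting material
10 | 2-bromo-5-[(E)-2-[3,5-bis(methoxymethoxy)phenyl]ethenyl]phenol | COCOc1cc(OCOC)cc(/C=C/c2ccc(Br)c(O)c2)c1 | intermediate
11 | rac-2-{2-bromo-5-[(E)-2-[3,5-bis(methoxymethoxy)phenyl]ethenyl]phenoxy}-1-[3,4-bis(methoxymethoxy)phenyl]-2-[3,5-bis(methoxymethoxy)phenyl]ethan-1-one | COCOc1cc(OCOC)cc(/C=C/c2ccc(Br)c(c2)OC(c2cc(OCOC)cc(OCOC)c2)C(=O)c2ccc(OCOC)c(OCOC)c2)c1 | intermediate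
12 | (1R,2R)-2-{2-bromo-5-[(E)-2-[3,5-bis(methoxymethoxy)phenyl]ethenyl]phenoxy}-1-[3,4-bis(methoxymethoxy)phenyl]-2-[3,5-bis(methoxymethoxy)phenyl]ethan-1-ol | COCOc1cc(OCOC)cc(/C=C/c2ccc(Br)c(c2)O[C@H](c2cc(OCOC)cc(OCOC)c2)[C@@H](c2ccc(OCOC)c(OCOC)c2)O)c1 | intermediate
13 | (2R,3R)-2-[3,4-bis(methoxymethoxy)phenyl]-3-[3,5-bis(methoxymethoxy)phenyl]-6-[(E)-2-[3,5-bis(methoxymethoxy)phenyl]ethenyl]-2,3-dihydro-1,4-benzodioxine | COCOc1cc(OCOC)cc(/C=C/c2ccc3c(c2)O[C@H](c2cc(OCOC)cc(OCOC)c2)[C@@H](c2ccc(OCOC)c(OCOC)c2)O3)c1 | intermediate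
14 | Maackin | Oc1cc(O)cc(/C=C/c2ccc3c(c2)O[C@H](c2cc(O)cc(O)c2)[C@@H](c2ccc(O)c(O)c2)O3)c1 | target

## Summary
Total steps: 10. Longest linear sequence: 7 (steps 1 or 2 → 3 → 4 → 7 → 8 → 9 → 10).

Three steps most likely to fail:

1. **Step 8 (ATH-DKR; syn/anti selectivity and rate on a hindered, electron-rich ketone).** Any anti isomer must be removed by chromatography, because it would converge on the enantiomer later. Fallback: if anti dominates, use the (R,R)-catalyst to obtain the (1S,2R) alcohol, close the ring as in step 9 to the cis-(2S,3R) dioxane, and after MOM removal epimerise C2 to trans through the p-quinone methide (K2CO3/MeOH or the acidic deprotection itself). This makes C3 the only catalyst-set centre and sets C2 thermodynamically.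

2. **Step 9 (Pd C–O closure; β-hydride elimination back to ketone, hindered secondary alkoxide).** Fallback: switch to a metal-free SNAr ring closure. Build ring A from 4-fluoro-3-hydroxybenzonitrile (etherify with 6, ATH-DKR, then KHMDS-mediated intramolecular SNAr para to the nitrile, still stereoretentive). Then reduce the nitrile with DIBAL-H to the 6-carbaldehyde and install the stilbene last by HWE olefination with diethyl 3,5-bis(methoxymethoxy)benzylphosphonate.

3. **Step 10 (six-fold acidic MOM removal on an oxidation- and acid-sensitive polyphenolic stilbene with a p-hydroxybenzylic aryl ether).** Fallback: change the protecting-group strategy to silyl ethers. Carry all six phenols as TIPS ethers (using K3PO4 instead of NaOtBu in step 3) and unmask with buffered fluoride (TBAF/AcOH, 0 °C), so no acid touches the final product.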